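## Retrosynthetic overview

1. Dinklagin A is traced back to its 5,6-dihydro form (C7 ketone, C6 sp3). Ring A is carried as a cyclohexane-1,3-dione and aromatised last by dehydrogenation.
2. Ring C is opened at C2–C3 and O1–C8a: a formal [4+2] between the C=O of 2,2-dimethyl-2H-chromene-6-carbaldehyde (C2=O1) and the diene C3=C4–C4a=C8a of the tris(silyl enol ether) of 4-acetyl-6-prenylcyclohexane-1,3-dione. This step also sets C2.
3. Enabling feature: C4=O (ring C), C8a–O1 and C7–OH (ring A) are 1,3,5-related along C4–C4a–C8a–C8–C7. At the dihydro level, ring A plus C3/C4 is therefore a cyclic 1,3,5-triketone, whose enol ether has a free nucleophilic CH2 (C3) and an oxygen leaving group on C8a.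
4. The triketone comes from 3-ethoxycyclohex-2-enone: prenyl at the future C6 by α′-alkylation, acetyl at the future C4a by dianion acylation. The aldehyde comes from 4-hydroxybenzaldehyde by propargyl ether Claisen rearrangement.
5. Ring order: pyran ring of the chromene, then ring C (key step), then aromatisation of ring A.

Key step: step 7

Assumption: the (S)-BINOL–titanium catalyst is taken to deliver the nucleophile to the Si face of the aromatic aldehyde, as in related BINOL–titanium aldol and allylation reactions; if the sense proves opposite, (R)-BINOL is used without other change.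

Remark: the polycarbonyl compounds are drawn as keto tautomers although they are largely enolised. The prenyl-bearing ring carbon is racemic until the last step, where it becomes aromatic.

## Route

Step 1
Reactants: 1 3-ethoxycyclohex-2-en-1-one; 2 1-bromo-3-methylbut-2-ene (prenyl bromide)
Product: 3 3-ethoxy-6-(3-methylbut-2-en-1-yl)cyclohex-2-en-1-one (racemic)
Conditions: LDA (1.1 equiv), THF, −78 °C; then 2, −78 °C to rt
Reagents that add atoms: none
Why: Stork–Danheiser alkylation, in which kinetic deprotonation of the vinylogous ester occurs only at the α′ carbon, so the prenyl group is placed regiospecifically on the carbon that becomes C6 of ring A.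

Step 2
Reactants: 3 3-ethoxy-6-(3-methylbut-2-en-1-yl)cyclohex-2-en-1-one
Product: 4 4-(3-methylbut-2-en-1-yl)cyclohexane-1,3-dione (racemic)
Conditions: 1 M HCl, THF, rt
Reagents that add atoms: water, O
Why: acid hydrolysis of the enol ether of a vinylogous ester to the 1,3-dione, mild enough to leave the trisubstituted alkene untouched.

Step 3
Reactants: 4 4-(3-methylbut-2-en-1-yl)cyclohexane-1,3-dione; 5 N-methoxy-N-methylacetamide
Product: 6 4-acetyl-6-(3-methylbut-2-en-1-yl)cyclohexane-1,3-dione (racemic, diastereomer and tautomer mixture)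
Conditions: LDA (2.3 equiv), THF/DMPU, −78 to −30 °C; then 5, −78 to 0 °C; 1 M HCl work-up
Reagents that add atoms: none
Why: Hauser-type C-acylation of a 1,3-diketone dianion, in which the second deprotonation should take the unhindered ring CH2 and not the prenyl-bearing CH, and the Weinreb amide holds the adduct as a stable chelate until work-up, so the acetyl group arrives on the future C4a.

Step 4
Reactants: 6 4-acetyl-6-(3-methylbut-2-en-1-yl)cyclohexane-1,3-dione
Product: 8 1-[1-(trimethylsilyloxy)ethenyl]-2,4-bis(trimethylsilyloxy)-5-(3-methylbut-2-en-1-yl)cyclohexa-1,3-diene (racemic), via bis(trimethylsilyl) dienol ether 7 (not isolated)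
Conditions: TMSCl (2.4 equiv), Et3N (2.6 equiv), Et2O, rt, filtration under argon; then LDA (1.15 equiv), THF, −78 °C, TMSCl (1.3 equiv); pentane, filtration, used crude
Reagents that add atoms: chlorotrimethylsilane, C[Si](C)(C)Cl
Why: two-stage Chan silylation of a β-polycarbonyl compound, in which soft enolisation caps the two acidic enols and kinetic deprotonation of the remaining methyl ketone (its only α-hydrogens) followed by O-silylation gives the terminal methylene of the triene.

Step 5
Reactants: 9 4-hydroxybenzaldehyde; 10 3-chloro-3-methylbut-1-yne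
Product: 11 4-[(2-methylbut-3-yn-2-yl)oxy]benzaldehyde
Conditions: DBU (1.3 equiv), CuCl2·2H2O (1 mol%), MeCN, 0 °C
Reagents that add atoms: none
Why: copper-catalysed O-alkylation of a phenol with a tertiary propargylic chloride, a standard entry to 1,1-dimethylpropargyl aryl ethers.

Step 6
Reactants: 11 4-[(2-methylbut-3-yn-2-yl)oxy]benzaldehyde
Product: 12 2,2-dimethyl-2H-chromene-6-carbaldehyde
Conditions: N,N-diethylaniline, 190 °C
Reagents that add atoms: none
Why: aryl propargyl ether Claisen rearrangement followed by [1,5]-hydrogen shift and oxa-6π electrocyclisation, which can give only one chromene because both ortho positions are equivalent.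

Step 7
Reactants: 8 1-[1-(trimethylsilyloxy)ethenyl]-2,4-bis(trimethylsilyloxy)-5-(3-methylbut-2-en-1-yl)cyclohexa-1,3-diene; 12 2,2-dimethyl-2H-chromene-6-carbaldehyde
Product: 15 (2S)-2-(2,2-dimethyl-2H-chromen-6-yl)-6-(3-methylbut-2-en-1-yl)-2,3,5,6,7,8-hexahydro-4H-chromene-4,7-dione (both C6 epimers), via silylated aldol adduct 13 (not isolated), via hydroxy triketone 14 (not isolated)
Conditions: 8 (1.3 equiv), Ti(OiPr)4 (10 mol%), (S)-BINOL (10 mol%), 4 Å MS, THF, −78 °C to rt; then TFA (3 equiv), CH2Cl2, −78 to 0 °C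
Reagents that add atoms: none
Why: Proposed new method: a catalytic enantioselective terminal aldol–cyclocondensation (formal hetero-Diels–Alder reaction) of a cyclic 1,3,5-tris(silyloxy)triene, in which the BINOL–titanium Lewis acid activates the aldehyde of 12, the terminal methylene of 8 (largest HOMO coefficient and the only unhindered nucleophilic carbon) attacks it in an open Mukaiyama-type transition state to make the C2–C3 bond, and acid then strips the silyl groups so that the new hydroxyl adds to the ring carbonyl C8a and water is lost to make the O1–C8a bond. The closest known reaction type is the Ti(OiPr)4/BINOL-catalysed Mukaiyama aldol addition of Chan-type 1,3-bis(silyloxy)dienes to aromatic aldehydes with TFA cyclisation to 2,3-dihydro-4H-pyran-4-ones, the stepwise counterpart of the Danishefsky hetero-Diels–Alder reaction. Ring C closes by 6-exo-trig addition of the hydroxyl to the C8a carbonyl followed by dehydration to the vinylogous ester. The C2 stereocentre is set by the catalyst, (S)-BINOL being chosen to direct attack to the Si face of the aldehyde and give the (S)-carbinol, while C6 is racemic and is erased in step 8, so both C6 epimers are carried on. Site selectivity for C3 over C4a and C8 is secured by the terminal unsubstituted methylene, closure on C8a and not C7 by ring size (six against eight), and the acid stage is kept cold and short to avoid ionisation at the p-alkoxybenzylic C2 and cyclisation of the prenyl group onto the C7 oxygen.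

Step 8
Reactants: 15 (2S)-2-(2,2-dimethyl-2H-chromen-6-yl)-6-(3-methylbut-2-en-1-yl)-2,3,5,6,7,8-hexahydro-4H-chromene-4,7-dione
Product: 16 Dinklagin A, (2S)-2-(2,2-dimethyl-2H-chromen-6-yl)-7-hydroxy-6-(3-methylbut-2-en-1-yl)-2,3-dihydro-4H-chromen-4-one
Conditions: DDQ (1.05 equiv), 1,4-dioxane, 10 °C to rt
Reagents that add atoms: none
Why: quinone dehydrogenation of a dihydroresorcinol-type ring, in which hydride abstraction from C5 of the enol form gives a cation stabilised by O1 (at C8a) and the C7 oxygen and loss of the C6 proton gives the phenol, so both C6 epimers converge and C2 is not touched.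

## Compound list

1 | 3-ethoxycyclohex-2-en-1-one | CCOC1=CC(=O)CCC1 | starting material
2 | 1-bromo-3-methylbut-2-ene | CC(C)=CCBr | starting material
3 | 3-ethoxy-6-(3-methylbut-2-en-1-yl)cyclohex-2-en-1-one (racemic) | CCOC1=CC(=O)C(CC=C(C)C)CC1 | intermediate
4 | 4-(3-methylbut-2-en-1-yl)cyclohexane-1,3-dione (racemic) | CC(C)=CCC1CCC(=O)CC1=O | intermediate
5 | N-methoxy-N-methylacetamide | CC(=O)N(C)OC | starting material
6 | 4-acetyl-6-(3-methylbut-2-en-1-yl)cyclohexane-1,3-dione (racemic, keto form drawn) | CC(=O)C1CC(CC=C(C)C)C(=O)CC1=O | intermediate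
7 | 1-[2,4-bis(trimethylsilyloxy)-5-(3-methylbut-2-en-1-yl)cyclohexa-1,3-dien-1-yl]ethanone (racemic, not isolated) | CC(=O)C1=C(O[Si](C)(C)C)C=C(O[Si](C)(C)C)C(CC=C(C)C)C1 | intermediate
8 | 1-[1-(trimethylsilyloxy)ethenyl]-2,4-bis(trimethylsilyloxy)-5-(3-methylbut-2-en-1-yl)cyclohexa-1,3-diene (racemic) | C=C(O[Si](C)(C)C)C1=C(O[Si](C)(C)C)C=C(O[Si](C)(C)C)C(CC=C(C)C)C1 | intermediate
9 | 4-hydroxybenzaldehyde | O=Cc1ccc(O)cc1 | starting material
10 | 3-chloro-3-methylbut-1-yne | C#CC(C)(C)Cl | starting material
11 | 4-[(2-methylbut-3-yn-2-yl)oxy]benzaldehyde | C#CC(C)(C)Oc1ccc(C=O)cc1 | intermediate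
12 | 2,2-dimethyl-2H-chromene-6-carbaldehyde | O=Cc1ccc2c(c1)C=CC(C)(C)O2 | intermediate
13 | silylated aldol adduct: (3S)-1-[2,4-bis(trimethylsilyloxy)-5-(3-methylbut-2-en-1-yl)cyclohexa-1,3-dien-1-yl]-3-(2,2-dimethyl-2H-chromen-6-yl)-3-(trimethylsilyloxy)propan-1-one (not isolated) | CC(C)=CCC1CC(C(=O)C[C@H](O[Si](C)(C)C)c2ccc3c(c2)C=CC(C)(C)O3)=C(O[Si](C)(C)C)C=C1O[Si](C)(C)C | intermediate
14 | hydroxy triketone: 4-[(3S)-3-(2,2-dimethyl-2H-chromen-6-yl)-3-hydroxypropanoyl]-6-(3-methylbut-2-en-1-yl)cyclohexane-1,3-dione (not isolated) | CC(C)=CCC1CC(C(=O)C[C@H](O)c2ccc3c(c2)C=CC(C)(C)O3)C(=O)CC1=O | intermediate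
15 | (2S)-2-(2,2-dimethyl-2H-chromen-6-yl)-6-(3-methylbut-2-en-1-yl)-2,3,5,6,7,8-hexahydro-4H-chromene-4,7-dione (both C6 epimers) | CC(C)=CCC1CC2=C(CC1=O)O[C@H](c1ccc3c(c1)C=CC(C)(C)O3)CC2=O | intermediate
16 | Dinklagin A, (2S)-2-(2,2-dimethyl-2H-chromen-6-yl)-7-hydroxy-6-(3-methylbut-2-en-1-yl)-2,3-dihydro-4H-chromen-4-one | CC(C)=CCc1cc2c(cc1O)O[C@H](c1ccc3c(c1)C=CC(C)(C)O3)CC2=O | target

## Step count and risks

Total step count: 8. Longest linear sequence: 6 steps (1, 2, 3, 4, 7, 8).

**Steps most likely to fail**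

**1. Step 7 (Proposed new method).** Turnover or facial discrimination of the BINOL–titanium catalyst may be poor with the bulky trisilylated triene, attack may occur through ring carbon C8, or the acid stage may ionise the p-alkoxybenzylic C2–O bond and erode the configuration.

The fallback uses known chemistry. It sets out from 12, with 4 as the second component, and rejoins the route at 15.
- An auxiliary-controlled titanium acetate aldol addition of (R)-3-acetyl-4-isopropyl-1,3-thiazolidine-2-thione to 12 (TiCl4, i-Pr2NEt, CH2Cl2, −78 °C) should give (3S)-3-(2,2-dimethyl-2H-chromen-6-yl)-3-hydroxy-1-[(4R)-4-isopropyl-2-thioxo-1,3-thiazolidin-3-yl]propan-1-one F1. The (4R)-auxiliary is written on the assumption of the usual chelated transition state; the diastereomers are separable by chromatography, so the antipodal auxiliary serves equally if the sense is reversed.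
- Silylation (TESCl, imidazole, DMF) gives the triethylsilyl ether F2.
- F2 is an active amide. It C-acylates the dianion of 4 under the conditions of step 3 to give 4-[(3S)-3-(2,2-dimethyl-2H-chromen-6-yl)-3-(triethylsilyloxy)propanoyl]-6-(3-methylbut-2-en-1-yl)cyclohexane-1,3-dione F3, with release of the auxiliary.
- TFA in CH2Cl2 at −20 to 0 °C removes the silyl group and drives the cyclodehydration through 14 to 15.

**2. Step 4.** Enolisation may go toward the wrong carbons (C7=C6 or C4=C4a in place of C7=C8 and C4=C3), giving a constitutionally non-uniform triene, and silyl groups may be lost by hydrolysis on handling.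

The fallback replaces exhaustive one-flask silylation by a differentiated, stepwise protection. It sets out from 6 and rejoins the route at 15.
- The free, unchelated C7 enol is silylated selectively (TIPSOTf 1.05 equiv, 2,6-lutidine, CH2Cl2, −78 °C) to the isolable 1-[2-hydroxy-4-(triisopropylsilyloxy)-5-(3-methylbut-2-en-1-yl)cyclohexa-1,3-dien-1-yl]ethanone F4, a plain chelated β-diketone enol.
- Chan bis-silylation of F4 (Et3N, TMSCl; then LDA, TMSCl) gives the constitutionally defined mixed triene 1-[1-(trimethylsilyloxy)ethenyl]-2-(trimethylsilyloxy)-4-(triisopropylsilyloxy)-5-(3-methylbut-2-en-1-yl)cyclohexa-1,3-diene F5.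
- F5 takes the place of 8 in step 7. The aldol adduct F6 (the analogue of 13 with a triisopropylsilyl group on the C7 oxygen) is desilylated by aqueous TFA to 14, which closes to 15.

**3. Step 8.** The quinone may over-oxidise the product (hydride abstraction at C2, or at the benzylic CH2 of the liberated ortho-prenylphenol followed by pyran closure), and the acidic hydroquinone may open ring C.

The fallback keeps the phenol masked through the oxidation. It sets out from 15 and rejoins the route at 16.
- Silylation (TBSOTf, 2,6-lutidine, CH2Cl2, −78 °C) gives the silyl dienol ether (2S)-7-(tert-butyldimethylsilyloxy)-2-(2,2-dimethyl-2H-chromen-6-yl)-6-(3-methylbut-2-en-1-yl)-2,3,5,6-tetrahydro-4H-chromen-4-one F7.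
- Dehydrogenation of the silyl dienol ether (DDQ 1.0 equiv, 2,6-lutidine, CH2Cl2, −20 °C) gives the aryl silyl ether (2S)-7-(tert-butyldimethylsilyloxy)-2-(2,2-dimethyl-2H-chromen-6-yl)-6-(3-methylbut-2-en-1-yl)-2,3-dihydro-4H-chromen-4-one F8, which cannot form an ortho-quinone methide.
- Et3N·3HF in THF at 0 °C frees the phenol to give 16 without basic conditions that would open ring C.

## Further compounds

F1 | step 7 | (3S)-3-(2,2-dimethyl-2H-chromen-6-yl)-3-hydroxy-1-[(4R)-4-isopropyl-2-thioxo-1,3-thiazolidin-3-yl]propan-1-one | CC(C)[C@@H]1CSC(=S)N1C(=O)C[C@H](O)c1ccc2c(c1)C=CC(C)(C)O2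
F2 | step 7 | (3S)-3-(2,2-dimethyl-2H-chromen-6-yl)-1-[(4R)-4-isopropyl-2-thioxo-1,3-thiazolidin-3-yl]-3-(triethylsilyloxy)propan-1-one | CC(C)[C@@H]1CSC(=S)N1C(=O)C[C@H](O[Si](CC)(CC)CC)c1ccc2c(c1)C=CC(C)(C)O2
F3 | step 7 | 4-[(3S)-3-(2,2-dimethyl-2H-chromen-6-yl)-3-(triethylsilyloxy)propanoyl]-6-(3-methylbut-2-en-1-yl)cyclohexane-1,3-dione | CC(C)=CCC1CC(C(=O)C[C@H](O[Si](CC)(CC)CC)c2ccc3c(c2)C=CC(C)(C)O3)C(=O)CC1=O
F4 | step 4 | 1-[2-hydroxy-4-(triisopropylsilyloxy)-5-(3-methylbut-2-en-1-yl)cyclohexa-1,3-dien-1-yl]ethanone (racemic) | CC(=O)C1=C(O)C=C(O[Si](C(C)C)(C(C)C)C(C)C)C(CC=C(C)C)C1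
F5 | step 4 | 1-[1-(trimethylsilyloxy)ethenyl]-2-(trimethylsilyloxy)-4-(triisopropylsilyloxy)-5-(3-methylbut-2-en-1-yl)cyclohexa-1,3-diene (racemic) | C=C(O[Si](C)(C)C)C1=C(O[Si](C)(C)C)C=C(O[Si](C(C)C)(C(C)C)C(C)C)C(CC=C(C)C)C1
F6 | step 4 | (3S)-3-(2,2-dimethyl-2H-chromen-6-yl)-1-[2-(trimethylsilyloxy)-4-(triisopropylsilyloxy)-5-(3-methylbut-2-en-1-yl)cyclohexa-1,3-dien-1-yl]-3-(trimethylsilyloxy)propan-1-one | CC(C)=CCC1CC(C(=O)C[C@H](O[Si](C)(C)C)c2ccc3c(c2)C=CC(C)(C)O3)=C(O[Si](C)(C)C)C=C1O[Si](C(C)C)(C(C)C)C(C)C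
F7 | step 8 | (2S)-7-(tert-butyldimethylsilyloxy)-2-(2,2-dimethyl-2H-chromen-6-yl)-6-(3-methylbut-2-en-1-yl)-2,3,5,6-tetrahydro-4H-chromen-4-one | CC(C)=CCC1CC2=C(C=C1O[Si](C)(C)C(C)(C)C)O[C@H](c1ccc3c(c1)C=CC(C)(C)O3)CC2=O
F8 | step 8 | (2S)-7-(tert-butyldimethylsilyloxy)-2-(2,2-dimethyl-2H-chromen-6-yl)-6-(3-methylbut-2-en-1-yl)-2,3-dihydro-4H-chromen-4-one | CC(C)=CCc1cc2c(cc1O[Si](C)(C)C(C)(C)C)O[C@H](c1ccc3c(c1)C=CC(C)(C)O3)CC2=O
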